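**Plan** (cembrane-type numbering: C1 is the ring-fusion carbon carrying the lactone α-carbon C15; C2 bears the lactone oxygen; ring alkenes C3=C4 and C7=C8; epoxide C11–C12; acetate on C13; methyls on C4, C8, C12; C16 is the lactone carbonyl, C17 the exocyclic methylene)
1. Cuts, in retrosynthetic order: C13–OAc (back to the 13-epi alcohol), the epoxide oxygen, C15=C17, the lactone O–C16 bond, then the carbocycle at C2–C3 together with C4–CH3; the open chain is cut at C1–C15, C13–C14 and C5–C6.
2. Enabling feature: in the 14-membered ring the oxygenated C2 is flanked by an E C3=C4 alkene whose C4 methyl is cis to C2. This is the pattern left when an aldehyde carbon and a methyl group add to the same side of a terminal C3≡C4 alkyne.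
3. Forward: the C3–C13 chain comes from geranyl bromide and a propargyl anion; C14–C1–C2 (allyl) and C15–C16 (bromoacetate, kept as a tert-butyl acetate arm through the ring closure) are then attached. Rings arise in the order carbocycle, γ-lactone, epoxide; C17 is added after lactonisation.
4. Stereochemistry: 7E from geranyl bromide, 11E from the SeO2 oxidation, 3E from syn carbometalation. C13 (R, deliberately epimeric) comes from Brown allylboration; C1 from trans alkylation of the C13-derived butyrolactone; C2 from 1,2-induction by C1 in the ring closure; C11/C12 from hydroxyl-directed erythro epoxidation; C13 is finally inverted to S by Mitsunobu acetylation.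

Key step: step 12

Remarks: numbered starting materials are 1, 2 and 20, all other atom donors stand on the reagent lines; species of catalytic cycles and metal alkoxides that merely take up a proton on work-up are not numbered; the CIP labels at C2 (2R in 21–25, 2S from 26 on) and C12 (12R in 28, 12S in 30) change only because substituent priorities change, the spatial arrangement being that of the target throughout.

**Route**

Step 1
Reactants: 1 geranyl bromide; 2 1-(trimethylsilyl)propyne
Product: 4 [(5E)-6,10-dimethylundeca-5,9-dien-1-yn-1-yl]trimethylsilane, via lithiated silylpropyne 3 (not isolated)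
Conditions: n-BuLi, THF, −78 °C; then 1, −78 °C → rt
Reagents that add atoms: none
Why: Lithiated 1-(trimethylsilyl)propyne is a propargyl anion equivalent that displaces the primary allylic bromide by SN2 alkylation at its silyl-free terminus (C5–C6 bond) without allene formation or allylic transposition, so the E geometry of geranyl bromide is kept.

Step 2
Reactants: 4 silyl dienyne
Product: 5 (2E,6E)-2,6-dimethyl-11-(trimethylsilyl)undeca-2,6-dien-10-yn-1-ol
Conditions: SeO2 (cat.), t-BuOOH, salicylic acid (cat.), CH2Cl2, rt
Reagents that add atoms: tert-butyl hydroperoxide, CC(C)(C)OO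
Why: Catalytic SeO2/t-BuOOH allylic oxidation (ene reaction, then [2,3]-sigmatropic shift) should attack the E methyl of the terminal, most electron-rich trisubstituted alkene and give the E allylic alcohol (oxygen on C13); any over-oxidised enal 6 is simply carried into step 3.

Step 3
Reactants: 5 allylic alcohol
Product: 6 (2E,6E)-2,6-dimethyl-11-(trimethylsilyl)undeca-2,6-dien-10-ynal
Conditions: TEMPO (cat.), PhI(OAc)2, CH2Cl2, rt
Reagents that add atoms: none
Why: Oxoammonium (TEMPO/PhI(OAc)2) oxidation converts the primary allylic alcohol into the enal without touching the alkenes or the silylalkyne and without E/Z isomerisation.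

Step 4
Reactants: 6 enal
Product: 8 (4R,5E,9E)-5,9-dimethyl-14-(trimethylsilyl)tetradeca-1,5,9-trien-13-yn-4-ol, via borinate ester 7 (not isolated)
Conditions: (+)-Ipc2BOMe, allylMgBr, Et2O, 0 °C; then 6, −78 °C; then NaBO3·4H2O, THF/H2O, rt
Reagents that add atoms: (+)-B-allyldiisopinocampheylborane, C=CCB([C@H]1C[C@H]2C[C@@H]([C@@H]1C)C2(C)C)[C@H]1C[C@H]2C[C@@H]([C@@H]1C)C2(C)C
Why: Brown asymmetric allylboration through a closed chair transition state forms C13–C14 and brings in C14–C1–C2; the (+)-reagent (from (−)-α-pinene) adds to the aldehyde face that gives the R carbinol when the aldehyde substituent outranks allyl, as the alkenyl group does here, so C13 is set as R.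

Step 5
Reactants: 8 homoallylic alcohol
Product: 10 (4R,5E,9E)-5,9-dimethyl-14-(trimethylsilyl)tetradeca-5,9-dien-13-yne-1,4-diol, via bis(9-BBN) adduct 9 (not isolated)
Conditions: 9-BBN (2.2 equiv), THF, 0 °C → rt; then NaBO3·4H2O, H2O, rt
Reagents that add atoms: sodium perborate tetrahydrate, [Na+].[Na+].O[B-]1(O)OO[B-](O)(O)OO1.O.O.O.O.O.O
Why: 9-BBN hydroborates the monosubstituted alkene anti-Markovnikov far faster than the trisubstituted alkenes or the silyl-capped alkyne (one equivalent is consumed by the hydroxyl as a borinate), and perborate oxidation, mild enough for the C–SiMe3 bond, replaces boron by OH; C13 is untouched.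

Step 6
Reactants: 10 1,4-diol
Product: 12 (5R)-5-[(2E,6E)-6-methyl-11-(trimethylsilyl)undeca-2,6-dien-10-yn-2-yl]oxolan-2-one, via lactol 11 (not isolated)
Conditions: TEMPO (cat.), PhI(OAc)2 (2.5 equiv), CH2Cl2, rt
Reagents that add atoms: none
Why: Oxidative lactonisation of a 1,4-diol: the primary alcohol is oxidised chemoselectively, the aldehyde is trapped by the C13 hydroxyl as lactol 11, and this is oxidised on to the γ-lactone, which ties C13–O and C2 into a five-membered ring.

Step 7
Reactants: 12 γ-lactone
Product: 14 tert-butyl 2-[(3R,5R)-5-[(2E,6E)-6-methyl-11-(trimethylsilyl)undeca-2,6-dien-10-yn-2-yl]-2-oxooxolan-3-yl]acetate, via lithium enolate 13 (not isolated)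
Conditions: LiN(SiMe3)2, THF, −78 °C; BrCH2CO2t-Bu, −78 → −40 °C
Reagents that add atoms: tert-butyl bromoacetate, CC(C)(C)OC(=O)CBr
Why: Enolate alkylation of a γ-substituted γ-butyrolactone takes place on the face opposite the γ (C13) substituent, so the acetate arm should enter trans to the alkenyl chain (1,3-induction), forming C1–C15 and setting C1 as R.

Step 8
Reactants: 14 trans-disubstituted lactone
Product: 15 tert-butyl (3R,5R,6E,10E)-5-hydroxy-3-[methoxy(methyl)carbamoyl]-6,10-dimethyl-15-(trimethylsilyl)pentadeca-6,10-dien-14-ynoate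
Conditions: MeNHOMe·HCl, AlMe3, CH2Cl2, 0 °C → rt; aq. potassium sodium tartrate
Reagents that add atoms: N,O-dimethylhydroxylamine hydrochloride, CNOC.Cl
Why: Weinreb aminolysis: the chloro(methyl)aluminium amide opens the γ-lactone at the acyl carbon much faster than it attacks the hindered tert-butyl ester, releasing the C13 hydroxyl and leaving C2 as an amide without disturbing C1.

Step 9
Reactants: 15 hydroxy Weinreb amide
Product: 16 tert-butyl (3R,5R,6E,10E)-5-[(tert-butyldimethylsilyl)oxy]-3-[methoxy(methyl)carbamoyl]-6,10-dimethyl-15-(trimethylsilyl)pentadeca-6,10-dien-14-ynoate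
Conditions: TBSOTf, 2,6-lutidine, CH2Cl2, −78 °C
Reagents that add atoms: tert-butyldimethylsilyl trifluoromethanesulfonate, CC(C)(C)[Si](C)(C)OS(=O)(=O)C(F)(F)F
Why: Silylation with the silyl triflate at low temperature caps the hindered secondary allylic alcohol before it can relactonise, and the TBS ether withstands the base, hydride, organozinc and enolate steps that follow.

Step 10
Reactants: 16 bis-silyl compound
Product: 17 tert-butyl (3R,5R,6E,10E)-5-[(tert-butyldimethylsilyl)oxy]-3-[methoxy(methyl)carbamoyl]-6,10-dimethylpentadeca-6,10-dien-14-ynoate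
Conditions: K2CO3, MeOH, rt
Reagents that add atoms: none
Why: Carbonate-mediated methanolysis (protodesilylation) cleaves only the alkynyl C–Si bond; the O-silyl ether, the tert-butyl ester and the Weinreb amide are stable, and the amide α-centre C1 is not epimerised by carbonate.

Step 11
Reactants: 17 terminal alkyne Weinreb amide
Product: 19 tert-butyl (3R,5R,6E,10E)-5-[(tert-butyldimethylsilyl)oxy]-3-formyl-6,10-dimethylpentadeca-6,10-dien-14-ynoate (seco ynal), via hemiaminal aluminate 18 (not isolated)
Conditions: i-Bu2AlH, THF, −78 °C; aq. potassium sodium tartrate, 0 °C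
Reagents that add atoms: none
Why: Hydride reduction of a Weinreb amide stops at the chelated hemiaminal aluminate 18, which releases the aldehyde only on work-up, so over-reduction is avoided and the less electrophilic tert-butyl ester is left; a cold, buffered work-up keeps the α-centre C1 intact.

Step 12
Reactants: 19 seco ynal; 20 dimethylzinc
Product: 21 tert-butyl 2-[(1R,2R,3E,7E,11E,13R)-13-[(tert-butyldimethylsilyl)oxy]-2-hydroxy-4,8,12-trimethylcyclotetradeca-3,7,11-trien-1-yl]acetate
Conditions: Ni(cod)2 (20 mol %), 20 (3 equiv), THF, 0 °C, 19 added by syringe pump (final ca. 3 mM); aq. NH4Cl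
Reagents that add atoms: none
Why: Proposed new method: zerovalent nickel is expected to bind the C2 aldehyde and the terminal C3≡C4 alkyne of 19 and couple them oxidatively to an oxanickelacyclopentene (C2–C3 formed, nickel on C4); methyl transfer from Me2Zn and C–C reductive elimination then put CH3 on C4 on the same side as C2, so the E alkene with the methyl cis to the carbinol follows from syn addition and not from ring thermodynamics. The closest known reactions are the Ni(cod)2/organozinc three-component alkylative coupling of aldehydes with terminal alkynes and the nickel-catalysed reductive macrocyclisation of terminal ynals; their combination in a macrocyclisation has not been shown. The 14-membered ring closes in the endo mode: the aldehyde carbon bonds to the unsubstituted alkyne terminus C3, as in the intermolecular couplings, and both alkyne carbons become ring members. The new C2 centre is governed by the adjacent C1 centre (1,2-induction, Felkin–Anh sense): the C1–C14 bond, which carries the tether and the bulky C13 silyloxy branch, should lie anti to the forming C2–C3 bond with the slim CH2CO2t-Bu arm beside the carbonyl oxygen, and attack past the C1 hydrogen then gives the C1/C2 relationship of the trans lactone; this prediction is the least certain element of the step. The step needs C3 over C4 attack, coupling before methyl transfer, ring closure over oligomerisation and the stated facial selectivity; these rest on the sterically differentiated terminal alkyne, a phosphine-free catalyst with a methyl donor lacking β-hydrogens (no reductive pathway, slow uncatalysed carbonyl addition), slow addition at high dilution and the C1 substitution pattern. The tert-butyl ester is chosen so that the zinc alkoxide of 21 does not lactonise in the flask.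

Step 13
Reactants: 21 macrocyclic hydroxy ester
Product: 22 (1R,2R,13R)-13-(tert-butyldimethylsilyloxy)-17-norcembra-3E,7E,11E-trien-16,2-olide (trans-fused γ-lactone; O on C2, C16 carbonyl, C15 methylene)
Conditions: KOt-Bu (cat.), THF, 0 °C
Reagents that add atoms: none
Why: Base-catalysed intramolecular transesterification (5-exo-trig lactonisation): the C2 alkoxide attacks the tert-butyl ester and expels tert-butoxide, which carries the chain; no bond at C2 is broken, so the trans-fused γ-lactone forms with retention.

Step 14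
Reactants: 22 trans-fused lactone
Product: 26 (1R,2S,13R)-13-(tert-butyldimethylsilyloxy)cembra-3E,7E,11E,15(17)-tetraen-16,2-olide, via lithium enolate 23 (not isolated), via Mannich base 24 (not isolated), via ammonium iodide 25 (not isolated)
Conditions: LiN(SiMe3)2, THF, −78 °C; CH2=NMe2+ I−, −78 °C → rt; MeI, MeOH, rt; aq. NaHCO3, CH2Cl2
Reagents that add atoms: N,N-dimethylmethyleneiminium iodide (Eschenmoser's salt), C=[N+](C)C.[I-]
Why: Lactone α-methylenation: Mannich reaction of the lithium enolate with Eschenmoser's salt, N-methylation and E1cB (Hofmann-type) loss of trimethylamine introduce C17 as the exocyclic methylene; the transient C15 centre is destroyed again and no other enolisable position is present.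

Step 15
Reactants: 26 silyl-protected methylene lactone
Product: 27 (1R,2S,13R)-13-hydroxycembra-3E,7E,11E,15(17)-tetraen-16,2-olide
Conditions: HF·pyridine, pyridine, THF, 0 °C → rt
Reagents that add atoms: none
Why: Fluoride-mediated Si–O cleavage under pyridine-buffered, weakly acidic conditions removes the TBS ether without adding a nucleophile to the Michael-accepting methylene lactone or ionising the allylic C2–O bond.

Step 16
Reactants: 27 13R allylic alcohol
Product: 28 (1R,2S,11R,12R,13R)-11,12-epoxy-13-hydroxycembra-3E,7E,15(17)-trien-16,2-olide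
Conditions: VO(acac)2 (cat.), t-BuOOH, CH2Cl2, 0 °C
Reagents that add atoms: tert-butyl hydroperoxide, CC(C)(C)OO
Why: Vanadium-catalysed hydroxyl-directed epoxidation acts only on the alkene allylic to the free C13 hydroxyl and delivers oxygen syn to it from the conformer that avoids allylic 1,2-strain between the C12 methyl and C14 (erythro mode), which from the 13R alcohol gives the epoxide configuration of the target; the electron-poor methylene and the remote alkenes are not touched.

Step 17
Reactants: 28 erythro epoxy alcohol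
Product: 30 target, (1R,2S,11R,12S,13S)-13-acetoxy-11,12-epoxycembra-3E,7E,15(17)-trien-16,2-olide, via alkoxyphosphonium acetate 29 (not isolated)
Conditions: PPh3, DIAD (premixed), AcOH, toluene, 0 °C → rt
Reagents that add atoms: acetic acid, CC(O)=O
Why: Mitsunobu esterification: the alcohol is activated as alkoxyphosphonium 29 and displaced by acetate in an SN2 reaction with inversion, turning 13R into the 13S acetate; premixing phosphine and azodicarboxylate keeps free phosphine away from the methylene lactone.

**Compound list**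

1 | geranyl bromide, (2E)-1-bromo-3,7-dimethylocta-2,6-diene | CC(C)=CCC/C(C)=C/CBr | starting material
2 | 1-(trimethylsilyl)propyne | CC#C[Si](C)(C)C | starting material
3 | [3-(trimethylsilyl)prop-2-yn-1-yl]lithium (not isolated) | [Li]CC#C[Si](C)(C)C | intermediate
4 | [(5E)-6,10-dimethylundeca-5,9-dien-1-yn-1-yl]trimethylsilane | CC(C)=CCC/C(C)=C/CCC#C[Si](C)(C)C | intermediate
5 | (2E,6E)-2,6-dimethyl-11-(trimethylsilyl)undeca-2,6-dien-10-yn-1-ol | OC/C(C)=C/CC/C(C)=C/CCC#C[Si](C)(C)C | intermediate
6 | (2E,6E)-2,6-dimethyl-11-(trimethylsilyl)undeca-2,6-dien-10-ynal | O=C/C(C)=C/CC/C(C)=C/CCC#C[Si](C)(C)C | intermediate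
7 | diisopinocampheylborinate ester of 8 (not isolated) | C=CC[C@@H](OB([C@H]1C[C@H]2C[C@@H]([C@@H]1C)C2(C)C)[C@H]1C[C@H]2C[C@@H]([C@@H]1C)C2(C)C)/C(C)=C/CC/C(C)=C/CCC#C[Si](C)(C)C | intermediate
8 | (4R,5E,9E)-5,9-dimethyl-14-(trimethylsilyl)tetradeca-1,5,9-trien-13-yn-4-ol | C=CC[C@@H](O)/C(C)=C/CC/C(C)=C/CCC#C[Si](C)(C)C | intermediate
9 | bis(9-BBN) adduct of 8, B-alkyl at the chain terminus and O-borinate at the carbinol (not isolated) | B1(CCC[C@@H](OB2C3CCCC2CCC3)/C(C)=C/CC/C(C)=C/CCC#C[Si](C)(C)C)C2CCCC1CCC2 | intermediate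
10 | (4R,5E,9E)-5,9-dimethyl-14-(trimethylsilyl)tetradeca-5,9-dien-13-yne-1,4-diol | OCCC[C@@H](O)/C(C)=C/CC/C(C)=C/CCC#C[Si](C)(C)C | intermediate
11 | (5R)-5-[(2E,6E)-6-methyl-11-(trimethylsilyl)undeca-2,6-dien-10-yn-2-yl]oxolan-2-ol, lactol (not isolated) | OC1CC[C@@H](O1)/C(C)=C/CC/C(C)=C/CCC#C[Si](C)(C)C | intermediate
12 | (5R)-5-[(2E,6E)-6-methyl-11-(trimethylsilyl)undeca-2,6-dien-10-yn-2-yl]oxolan-2-one | O=C1CC[C@@H](O1)/C(C)=C/CC/C(C)=C/CCC#C[Si](C)(C)C | intermediate
13 | lithium enolate of 12 (not isolated) | [Li]OC1=CC[C@@H](O1)/C(C)=C/CC/C(C)=C/CCC#C[Si](C)(C)C | intermediate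
14 | tert-butyl 2-[(3R,5R)-5-[(2E,6E)-6-methyl-11-(trimethylsilyl)undeca-2,6-dien-10-yn-2-yl]-2-oxooxolan-3-yl]acetate | O=C1[C@@H](CC(=O)OC(C)(C)C)C[C@@H](O1)/C(C)=C/CC/C(C)=C/CCC#C[Si](C)(C)C | intermediate
15 | tert-butyl (3R,5R,6E,10E)-5-hydroxy-3-[methoxy(methyl)carbamoyl]-6,10-dimethyl-15-(trimethylsilyl)pentadeca-6,10-dien-14-ynoate | CON(C)C(=O)[C@@H](CC(=O)OC(C)(C)C)C[C@@H](O)/C(C)=C/CC/C(C)=C/CCC#C[Si](C)(C)C | intermediate
16 | tert-butyl (3R,5R,6E,10E)-5-[(tert-butyldimethylsilyl)oxy]-3-[methoxy(methyl)carbamoyl]-6,10-dimethyl-15-(trimethylsilyl)pentadeca-6,10-dien-14-ynoate | CON(C)C(=O)[C@@H](CC(=O)OC(C)(C)C)C[C@@H](O[Si](C)(C)C(C)(C)C)/C(C)=C/CC/C(C)=C/CCC#C[Si](C)(C)C | intermediate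
17 | tert-butyl (3R,5R,6E,10E)-5-[(tert-butyldimethylsilyl)oxy]-3-[methoxy(methyl)carbamoyl]-6,10-dimethylpentadeca-6,10-dien-14-ynoate | CON(C)C(=O)[C@@H](CC(=O)OC(C)(C)C)C[C@@H](O[Si](C)(C)C(C)(C)C)/C(C)=C/CC/C(C)=C/CCC#C | intermediate
18 | diisobutylaluminium N-methoxy-N-methyl hemiaminal (aluminate chelate) leading to 19 (not isolated) | CON(C)C(O[Al](CC(C)C)CC(C)C)[C@@H](CC(=O)OC(C)(C)C)C[C@@H](O[Si](C)(C)C(C)(C)C)/C(C)=C/CC/C(C)=C/CCC#C | intermediate
19 | seco ynal, tert-butyl (3R,5R,6E,10E)-5-[(tert-butyldimethylsilyl)oxy]-3-formyl-6,10-dimethylpentadeca-6,10-dien-14-ynoate | O=C[C@@H](CC(=O)OC(C)(C)C)C[C@@H](O[Si](C)(C)C(C)(C)C)/C(C)=C/CC/C(C)=C/CCC#C | intermediate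
20 | dimethylzinc | C[Zn]C | starting material
21 | tert-butyl 2-[(1R,2R,3E,7E,11E,13R)-13-[(tert-butyldimethylsilyl)oxy]-2-hydroxy-4,8,12-trimethylcyclotetradeca-3,7,11-trien-1-yl]acetate | O[C@H]1/C=C(\C)CC/C=C(\C)CC/C=C(\C)[C@H](O[Si](C)(C)C(C)(C)C)C[C@@H]1CC(=O)OC(C)(C)C | intermediate
22 | (1R,2R,13R)-13-(tert-butyldimethylsilyloxy)-17-norcembra-3E,7E,11E-trien-16,2-olide | O=C1O[C@H]2/C=C(\C)CC/C=C(\C)CC/C=C(\C)[C@H](O[Si](C)(C)C(C)(C)C)C[C@@H]2C1 | intermediate
23 | lithium enolate of 22 (not isolated) | [Li]OC=1O[C@H]2/C=C(\C)CC/C=C(\C)CC/C=C(\C)[C@H](O[Si](C)(C)C(C)(C)C)C[C@@H]2C=1 | intermediate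
24 | 15-(dimethylaminomethyl) derivative of 22, Mannich base (not isolated) | O=C1O[C@H]2/C=C(\C)CC/C=C(\C)CC/C=C(\C)[C@H](O[Si](C)(C)C(C)(C)C)C[C@@H]2C1CN(C)C | intermediate
25 | 15-(trimethylammoniomethyl) iodide of 22 (not isolated) | O=C1O[C@H]2/C=C(\C)CC/C=C(\C)CC/C=C(\C)[C@H](O[Si](C)(C)C(C)(C)C)C[C@@H]2C1C[N+](C)(C)C.[I-] | intermediate
26 | (1R,2S,13R)-13-(tert-butyldimethylsilyloxy)cembra-3E,7E,11E,15(17)-tetraen-16,2-olide | C=C1C(=O)O[C@H]2/C=C(\C)CC/C=C(\C)CC/C=C(\C)[C@H](O[Si](C)(C)C(C)(C)C)C[C@H]12 | intermediate
27 | (1R,2S,13R)-13-hydroxycembra-3E,7E,11E,15(17)-tetraen-16,2-olide | C=C1C(=O)O[C@H]2/C=C(\C)CC/C=C(\C)CC/C=C(\C)[C@H](O)C[C@H]12 | intermediate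
28 | (1R,2S,11R,12R,13R)-11,12-epoxy-13-hydroxycembra-3E,7E,15(17)-trien-16,2-olide | C=C1C(=O)O[C@H]2/C=C(\C)CC/C=C(\C)CC[C@H]3O[C@]3(C)[C@H](O)C[C@H]12 | intermediate
29 | C13 alkoxytriphenylphosphonium acetate of 28 (not isolated) | C=C1C(=O)O[C@H]2/C=C(\C)CC/C=C(\C)CC[C@H]3O[C@]3(C)[C@H](O[P+](c4ccccc4)(c4ccccc4)c4ccccc4)C[C@H]12.CC(=O)[O-] | intermediate
30 | CNP0146076.5, (1R,2S,11R,12S,13S)-13-acetoxy-11,12-epoxycembra-3E,7E,15(17)-trien-16,2-olide | C=C1C(=O)O[C@H]2/C=C(\C)CC/C=C(\C)CC[C@H]3O[C@]3(C)[C@@H](OC(C)=O)C[C@H]12 | target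

**Totals and risks**

Total steps: 17. Longest linear sequence: 17 (from geranyl bromide 1).

Steps most likely to fail:

1. Step 12 (proposed new method). The nickel catalyst may be diverted into alkyne oligomerisation, bonding at C4 (exo closure) or methyl transfer to the aldehyde before C–C coupling, and the facial discrimination at C2 may be insufficient or opposite to the prediction. Fallback with known chemistry, setting out from 17 and returning at 21: zirconium-catalysed carboalumination of the terminal alkyne (AlMe3, Cp2ZrCl2, CH2Cl2, low temperature, a medium the Weinreb amide already tolerates in step 8) followed by iodinolysis should give the E vinyl iodide Weinreb amide F1, with the C4 methyl in place and iodine on C3. Reduction with i-Bu2AlH should then give the iodo aldehyde F2, and Nozaki–Hiyama–Kishi macrocyclisation (CrCl2, NiCl2 cat., DMSO/THF, high dilution) forms the same C2–C3 bond with retention of alkene geometry to deliver 21. Should either closure give both C2 epimers, the mixture would be oxidised with Dess–Martin periodinane to the macrocyclic enone F3 and reduced back to 21 with (S)-Me-CBS/catecholborane, the conjugated alkenyl arm being taken as the large group.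

2. Step 17. The C13 alcohol is flanked by the fully substituted epoxide carbon C12, so the SN2 displacement may be slow and give way to elimination, retention through an acyloxyphosphonium species, or conjugate addition of phosphine to the methylene lactone. Fallback, setting out from 28 and returning at 30: Dess–Martin oxidation to the epoxy ketone F4; reagent-controlled reduction with (R)-Me-CBS/catecholborane (C12 as the large group) to the 13S epoxy alcohol F5; acetylation with Ac2O, DMAP and pyridine to give 30.

3. Step 16. The conformational demands of the macrocycle may override the acyclic 1,2-strain model and erode the facial selectivity of the directed epoxidation. Fallback, setting out from 27 and returning at 28: Sharpless asymmetric epoxidation with Ti(Oi-Pr)4, D-(−)-diisopropyl tartrate and t-BuOOH. The 13R alcohol is the fast-reacting (matched) enantiomer for this tartrate, so reagent control and substrate preference both point to the same erythro epoxy alcohol; no new compound is involved.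

**Further compounds**

F1 | step 12 | tert-butyl (3R,5R,6E,10E,14E)-5-[(tert-butyldimethylsilyl)oxy]-15-iodo-3-[methoxy(methyl)carbamoyl]-6,10,14-trimethylpentadeca-6,10,14-trienoate | CON(C)C(=O)[C@@H](CC(=O)OC(C)(C)C)C[C@@H](O[Si](C)(C)C(C)(C)C)/C(C)=C/CC/C(C)=C/CC/C(C)=C/I
F2 | step 12 | tert-butyl (3R,5R,6E,10E,14E)-5-[(tert-butyldimethylsilyl)oxy]-3-formyl-15-iodo-6,10,14-trimethylpentadeca-6,10,14-trienoate | O=C[C@@H](CC(=O)OC(C)(C)C)C[C@@H](O[Si](C)(C)C(C)(C)C)/C(C)=C/CC/C(C)=C/CC/C(C)=C/I
F3 | step 12 | tert-butyl 2-[(1R,3E,7E,11E,13R)-13-[(tert-butyldimethylsilyl)oxy]-4,8,12-trimethyl-2-oxocyclotetradeca-3,7,11-trien-1-yl]acetate | O=C1/C=C(\C)CC/C=C(\C)CC/C=C(\C)[C@H](O[Si](C)(C)C(C)(C)C)C[C@@H]1CC(=O)OC(C)(C)C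
F0 | step 16 | none | none
F4 | step 17 | (1R,2S,11R,12S)-11,12-epoxy-13-oxocembra-3E,7E,15(17)-trien-16,2-olide | C=C1C(=O)O[C@H]2/C=C(\C)CC/C=C(\C)CC[C@H]3O[C@]3(C)C(=O)C[C@H]12
F5 | step 17 | (1R,2S,11R,12R,13S)-11,12-epoxy-13-hydroxycembra-3E,7E,15(17)-trien-16,2-olide | C=C1C(=O)O[C@H]2/C=C(\C)CC/C=C(\C)CC[C@H]3O[C@]3(C)[C@@H](O)C[C@H]12
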